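## Retrosynthetic overview

1. The keto acid comes from a bicyclic hydroxy aldehyde by two late oxidations (aldehyde to acid, carbinol to ketone).
2. Both rings form in one step by an intramolecular Diels–Alder reaction of a linear (2E,7E,9E,11E)-tetraenal: the six-membered ring by the cycloaddition, the five-membered ring at the same moment from the three-carbon tether.
3. The triene is cut at its central sp2–sp2 single bond: Negishi coupling of an alkenylzirconium (from an ethyl alkyne) with a styryl bromodiene.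
4. The C5–C6 bond and the C5/C6 stereocentres come from a Marshall anti-propargylation of a C1–C5 aldehyde with an enantiopure propargylic mesylate.
5. The C4 stereocentre and the enoate come from an organocatalytic α-hydroxymethylation of a simple aldehyde, trapped by Wittig olefination.

Assumption: in the Why lines C1–C12 number the open chain of the Diels–Alder precursor (C1 ends as the CO2H carbon); reagents and catalysts named only under Conditions are bought.

## Route

Step 1
Reactants: 1 triphenylphosphine; 2 ethyl 2-bromobutanoate (racemic)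
Product: 4 ethyl 2-(triphenyl-λ5-phosphanylidene)butanoate, via phosphonium bromide 3 (not isolated)
Conditions: PhMe, 90 °C; then aq. NaOH, CH2Cl2, rt
Reagents that add atoms: none
Why: SN2 quaternisation of the phosphine by the α-bromo ester and deprotonation of the salt give the ester-stabilised Wittig ylide (phosphonium ylide formation); no stereocentre is involved.

Step 2
Reactants: 5 butanal; 6 formaldehyde (37% aq.); 4 ethyl 2-(triphenyl-λ5-phosphanylidene)butanoate
Product: 8 ethyl (2E,4S)-2-ethyl-4-(hydroxymethyl)hex-2-enoate, via (2R)-2-(hydroxymethyl)butanal 7 (not isolated)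
Conditions: (S)-2-[diphenyl(trimethylsilyloxy)methyl]pyrrolidine (10 mol %), KH2PO4/K2HPO4 buffer (pH 7), PhMe, rt; then 4 (3 equiv), CH2Cl2, rt
Reagents that add atoms: none
Why: Enamine-catalysed asymmetric cross-aldol reaction (α-hydroxymethylation) in which the diaryl(silyloxy)methyl group shields one enamine face, so formaldehyde adds to the Si face and sets the stereocentre (2R in 7, written 4S in 8), and the stabilised ylide then traps the labile β-hydroxy aldehyde in an E-selective Wittig olefination.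

Step 3
Reactants: 8 ethyl (2E,4S)-2-ethyl-4-(hydroxymethyl)hex-2-enoate
Product: 9 ethyl (2E,4S)-2-ethyl-4-formylhex-2-enoate
Conditions: DMP (1.2 equiv), pyridine, CH2Cl2, 0 °C, 30 min; used crude at once
Reagents that add atoms: none
Why: Dess–Martin oxidation takes the primary alcohol to the aldehyde without a base strong enough to enolise the doubly activated C4–H, so the 4S centre is kept provided 9 is used immediately.

Step 4
Reactants: 10 hex-3-yn-2-one
Product: 11 (2R)-hex-3-yn-2-ol
Conditions: RuCl[(R,R)-TsNCH(Ph)CH(Ph)NH2](p-cymene) (1 mol %), i-PrOH, rt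
Reagents that add atoms: none
Why: Noyori asymmetric transfer hydrogenation of the ynone, in which the (R,R)-diamine ruthenium hydride delivers hydride to the carbonyl face that gives the (R)-propargylic alcohol.

Step 5
Reactants: 11 (2R)-hex-3-yn-2-ol
Product: 12 (2R)-hex-3-yn-2-yl methanesulfonate
Conditions: MsCl, Et3N, CH2Cl2, −78 °C
Reagents that add atoms: methanesulfonyl chloride, CS(=O)(=O)Cl
Why: Sulfonylation at oxygen (mesylation) activates the propargylic position and leaves the stereocentre untouched.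

Step 6
Reactants: 9 ethyl (2E,4S)-2-ethyl-4-formylhex-2-enoate; 12 (2R)-hex-3-yn-2-yl methanesulfonate
Product: 14 ethyl (2E,4S,5R,6S)-2,4-diethyl-5-hydroxy-6-methyldec-2-en-7-ynoate, via allenylindium reagent 13 (not isolated)
Conditions: 12 (1.5 equiv), Pd(OAc)2 (5 mol %), PPh3 (5 mol %), InI (1.5 equiv), THF–HMPA 3:1, rt; H2O work-up
Reagents that add atoms: none
Why: Marshall propargylation, in which zerovalent palladium adds to 12 in anti SN2' fashion, transmetalation with InI gives the chiral allenylindium 13, and its cyclic SE2' addition to 9 gives the anti homopropargylic alcohol, the (R)-mesylate fixing 6S and 5R in a pairing that is Felkin-matched with the 4S centre.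

Step 7
Reactants: 14 ethyl (2E,4S,5R,6S)-2,4-diethyl-5-hydroxy-6-methyldec-2-en-7-ynoate
Product: 15 (2E,4S,5R,6S)-2,4-diethyl-6-methyldec-2-en-7-yne-1,5-diol
Conditions: i-Bu2AlH (3.5 equiv), CH2Cl2, −78 °C; aq. potassium sodium tartrate
Reagents that add atoms: none
Why: 1,2-Reduction of the enoate by the aluminium hydride (DIBAL reduction) gives the allylic alcohol, while the internal alkyne, the trisubstituted alkene and the stereocentres are untouched at −78 °C.

Step 8
Reactants: 16 2-ethylacrolein
Product: 18 (2E)-3-bromo-2-ethylprop-2-enal, via dibromo aldehyde 17 (not isolated)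
Conditions: Br2, CH2Cl2, −78 → 0 °C; then Et3N, 0 °C → rt
Reagents that add atoms: bromine, BrBr
Why: Electrophilic bromine addition to the alkene followed by E2 loss of HBr through the more acidic BrCH2 hydrogen gives the β-bromo enal, the E isomer (Br trans to CHO) being the thermodynamically favoured one.

Step 9
Reactants: 19 diethyl benzylphosphonate; 18 (2E)-3-bromo-2-ethylprop-2-enal
Product: 21 [(1E,3E)-4-bromo-3-ethylbuta-1,3-dien-1-yl]benzene, via sodium phosphonate carbanion 20 (not isolated)
Conditions: NaH, THF, 0 °C; then 18, 0 °C → rt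
Reagents that add atoms: none
Why: Horner–Wadsworth–Emmons olefination of the aldehyde by the benzylic phosphonate anion gives the E styrene, and the vinylic bromide and the existing E alkene are kept.

Step 10
Reactants: 15 (2E,4S,5R,6S)-2,4-diethyl-6-methyldec-2-en-7-yne-1,5-diol; 21 [(1E,3E)-4-bromo-3-ethylbuta-1,3-dien-1-yl]benzene
Product: 24 (2E,4S,5S,6S,7E,9E,11E)-2,4,8,10-tetraethyl-6-methyl-12-phenyldodeca-2,7,9,11-tetraene-1,5-diol, via alkenylzirconocene chloride 22 (not isolated), via alkenylzinc chloride 23 (not isolated)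
Conditions: Cp2Zr(H)Cl (3.4 equiv), THF, 50 °C; then ZnCl2 (1.2 equiv), Pd(PPh3)4 (5 mol %), 21 (1.2 equiv), THF, rt; aq. NH4Cl
Reagents that add atoms: none
Why: Negishi coupling after syn hydrozirconation, in which Zr–H adds cis across the alkyne and equilibrates to the isomer with zirconium on the less hindered ethyl-bearing C8 (two further equivalents only cap the hydroxyls as alkoxides), and Zr-to-Zn transmetalation and palladium-catalysed coupling proceed with retention at both alkenyl carbons to give the (7E,9E,11E)-triene.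

Step 11
Reactants: 24 (2E,4S,5S,6S,7E,9E,11E)-2,4,8,10-tetraethyl-6-methyl-12-phenyldodeca-2,7,9,11-tetraene-1,5-diol
Product: 26 (1S,2S,3S,3aR,4R,5S,7aR)-3,4,5,7-tetraethyl-2-hydroxy-1-methyl-5-[(E)-2-phenylethenyl]-2,3,3a,4,5,7a-hexahydro-1H-indene-4-carbaldehyde, via tetraenal 25 (not isolated)
Conditions: MnO2 (20 equiv), CH2Cl2, rt; filter; then PhMe, 2,6-di-tert-butyl-4-methylphenol (5 mol %), 100 °C
Reagents that add atoms: none
Why: Selective allylic oxidation by MnO2 followed by a thermal intramolecular Diels–Alder reaction through the formyl-endo transition state that gives the trans ring fusion, in which allylic 1,3-strain at the 4S and 6S centres (each C–H eclipsing its neighbouring alkene) fixes the reacting faces of enal and diene, so 3aR, 4R, 5S and 7aR follow from the E geometries.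

Step 12
Reactants: 26 (1S,2S,3S,3aR,4R,5S,7aR)-3,4,5,7-tetraethyl-2-hydroxy-1-methyl-5-[(E)-2-phenylethenyl]-2,3,3a,4,5,7a-hexahydro-1H-indene-4-carbaldehyde
Product: 27 (1S,2S,3S,3aR,4R,5S,7aR)-3,4,5,7-tetraethyl-2-hydroxy-1-methyl-5-[(E)-2-phenylethenyl]-2,3,3a,4,5,7a-hexahydro-1H-indene-4-carboxylic acid
Conditions: NaClO2, NaH2PO4, 2-methylbut-2-ene, t-BuOH–H2O, 0 °C → rt
Reagents that add atoms: sodium chlorite, [Na+].[O-]Cl=O
Why: Pinnick (Lindgren–Kraus) oxidation converts the hindered, non-enolisable aldehyde into the acid while 2-methylbut-2-ene removes HOCl, so the alkenes, the secondary alcohol and all stereocentres are unaffected.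

Step 13
Reactants: 27 (1S,2S,3S,3aR,4R,5S,7aR)-3,4,5,7-tetraethyl-2-hydroxy-1-methyl-5-[(E)-2-phenylethenyl]-2,3,3a,4,5,7a-hexahydro-1H-indene-4-carboxylic acid
Product: 28 (1S,3S,3aR,4R,5S,7aR)-3,4,5,7-tetraethyl-1-methyl-2-oxo-5-[(E)-2-phenylethenyl]-2,3,3a,4,5,7a-hexahydro-1H-indene-4-carboxylic acid
Conditions: DMP, CH2Cl2, rt
Reagents that add atoms: none
Why: Dess–Martin oxidation of the secondary alcohol gives the cyclopentanone, whose flanking ring carbons 1 and 3 already carry the thermodynamically preferred configurations (each alkyl group trans to the neighbouring ring-fusion substituent) and are not epimerised under these neutral conditions.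

## Compound list

1 | triphenylphosphine | c1ccc(cc1)P(c1ccccc1)c1ccccc1 | starting material
2 | ethyl 2-bromobutanoate (racemic) | CCC(Br)C(=O)OCC | starting material
3 | (1-ethoxy-1-oxobutan-2-yl)triphenylphosphonium bromide | CCC(C(=O)OCC)[P+](c1ccccc1)(c1ccccc1)c1ccccc1.[Br-] | intermediate (not isolated)
4 | ethyl 2-(triphenyl-λ5-phosphanylidene)butanoate | CCC(C(=O)OCC)=P(c1ccccc1)(c1ccccc1)c1ccccc1 | intermediate
5 | butanal | CCCC=O | starting material
6 | formaldehyde | C=O | starting material
7 | (2R)-2-(hydroxymethyl)butanal | CC[C@H](CO)C=O | intermediate (not isolated)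
8 | ethyl (2E,4S)-2-ethyl-4-(hydroxymethyl)hex-2-enoate | CC[C@H](CO)/C=C(\CC)C(=O)OCC | intermediate
9 | ethyl (2E,4S)-2-ethyl-4-formylhex-2-enoate | CC[C@H](C=O)/C=C(\CC)C(=O)OCC | intermediate
10 | hex-3-yn-2-one | CCC#CC(C)=O | starting material
11 | (2R)-hex-3-yn-2-ol | CCC#C[C@@H](C)O | intermediate
12 | (2R)-hex-3-yn-2-yl methanesulfonate | CCC#C[C@@H](C)OS(C)(=O)=O | intermediate
13 | (aS)-hexa-2,3-dien-4-yl(iodo)indium methanesulfonate | CC([H])=[C@@]=C(CC)[In](I)OS(C)(=O)=O | intermediate (not isolated)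
14 | ethyl (2E,4S,5R,6S)-2,4-diethyl-5-hydroxy-6-methyldec-2-en-7-ynoate | CCC#C[C@H](C)[C@H](O)[C@@H](CC)/C=C(\CC)C(=O)OCC | intermediate
15 | (2E,4S,5R,6S)-2,4-diethyl-6-methyldec-2-en-7-yne-1,5-diol | CCC#C[C@H](C)[C@H](O)[C@@H](CC)/C=C(\CC)CO | intermediate
16 | 2-ethylacrolein (2-methylidenebutanal) | CCC(=C)C=O | starting material
17 | 2-bromo-2-(bromomethyl)butanal (racemic) | CCC(Br)(CBr)C=O | intermediate (not isolated)
18 | (2E)-3-bromo-2-ethylprop-2-enal | Br/C=C(\CC)C=O | intermediate
19 | diethyl benzylphosphonate | CCOP(=O)(Cc1ccccc1)OCC | starting material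
20 | sodium (diethoxyphosphoryl)(phenyl)methanide | [Na+].CCOP(=O)([CH-]c1ccccc1)OCC | intermediate (not isolated)
21 | [(1E,3E)-4-bromo-3-ethylbuta-1,3-dien-1-yl]benzene | Br/C=C(\CC)/C=C/c1ccccc1 | intermediate
22 | C8-alkenylzirconocene chloride from 15: Zr on C8 cis to the C7–H, both oxygens as O–Zr(Cp)2Cl (Cp drawn σ-bonded) | CC/C(=C\[C@H](C)[C@H](O[Zr](Cl)(C1C=CC=C1)C1C=CC=C1)[C@@H](CC)/C=C(\CC)CO[Zr](Cl)(C1C=CC=C1)C1C=CC=C1)[Zr](Cl)(C1C=CC=C1)C1C=CC=C1 | intermediate (not isolated)
23 | the corresponding C8-alkenylzinc chloride, oxygens still as O–Zr(Cp)2Cl | CC/C(=C\[C@H](C)[C@H](O[Zr](Cl)(C1C=CC=C1)C1C=CC=C1)[C@@H](CC)/C=C(\CC)CO[Zr](Cl)(C1C=CC=C1)C1C=CC=C1)[Zn]Cl | intermediate (not isolated)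
24 | (2E,4S,5S,6S,7E,9E,11E)-2,4,8,10-tetraethyl-6-methyl-12-phenyldodeca-2,7,9,11-tetraene-1,5-diol (C5 is unchanged in space; the descriptor changes from R to S by priority only) | c1ccccc1/C=C/C(CC)=C/C(CC)=C/[C@H](C)[C@H](O)[C@@H](CC)/C=C(\CC)CO | intermediate
25 | (2E,4S,5S,6S,7E,9E,11E)-2,4,8,10-tetraethyl-5-hydroxy-6-methyl-12-phenyldodeca-2,7,9,11-tetraenal | c1ccccc1/C=C/C(CC)=C/C(CC)=C/[C@H](C)[C@H](O)[C@@H](CC)/C=C(\CC)C=O | intermediate (not isolated)
26 | (1S,2S,3S,3aR,4R,5S,7aR)-3,4,5,7-tetraethyl-2-hydroxy-1-methyl-5-[(E)-2-phenylethenyl]-2,3,3a,4,5,7a-hexahydro-1H-indene-4-carbaldehyde | CCC1=C[C@@](/C=C/c2ccccc2)(CC)[C@](CC)(C=O)[C@@H]2[C@@H]1[C@H](C)[C@H](O)[C@H]2CC | intermediate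
27 | (1S,2S,3S,3aR,4R,5S,7aR)-3,4,5,7-tetraethyl-2-hydroxy-1-methyl-5-[(E)-2-phenylethenyl]-2,3,3a,4,5,7a-hexahydro-1H-indene-4-carboxylic acid | CCC1=C[C@@](/C=C/c2ccccc2)(CC)[C@](CC)(C(=O)O)[C@@H]2[C@@H]1[C@H](C)[C@H](O)[C@H]2CC | intermediate
28 | (1S,3S,3aR,4R,5S,7aR)-3,4,5,7-tetraethyl-1-methyl-2-oxo-5-[(E)-2-phenylethenyl]-2,3,3a,4,5,7a-hexahydro-1H-indene-4-carboxylic acid | CCC1=C[C@@](/C=C/c2ccccc2)(CC)[C@](CC)(C(=O)O)[C@@H]2[C@@H]1[C@H](C)C(=O)[C@H]2CC | target

## Step count and risks

Total step count: 13. Longest linear sequence: 9 steps (steps 1, 2, 3, 6, 7, 10, 11, 12, 13).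

Step 2 (one-pot hydroxymethylation and Wittig trapping). The enamine aldol may give modest ee, or lose material to 2-ethylacrolein and to a second hydroxymethylation before the ylide captures 7. The fallback is auxiliary-controlled; it sets out from ylide 4 and comes back to the route at 8 by way of 7. Bought (4S)-4-benzyl-3-butanoyl-1,3-oxazolidin-2-one is hydroxymethylated through its titanium enolate (TiCl4, i-Pr2NEt, 1,3,5-trioxane, CH2Cl2, 0 °C), the electrophile entering opposite the benzyl group, to give (4S)-4-benzyl-3-[(2R)-2-(hydroxymethyl)butanoyl]-1,3-oxazolidin-2-one F1. Transamidation (MeNHOMe·HCl, AlMe3, CH2Cl2) gives (2R)-2-(hydroxymethyl)-N-methoxy-N-methylbutanamide F2. Reduction (i-Bu2AlH, THF, −78 °C) gives 7, which is trapped with 4 as in step 2 to give 8.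

Step 3 (aldehyde 9; any damage would show in step 6). The C4–H of 9 is α to the formyl group and γ to the enoate, so 9 may racemise or move into conjugation before the allenylindium reagent captures it. The fallback postpones the enoate; it sets out from 5 and 6 and comes back at 14. With the enantiomeric catalyst (R)-2-[diphenyl(trimethylsilyloxy)methyl]pyrrolidine, 5 and 6 give (2S)-2-(hydroxymethyl)butanal F3. Silylation in the same flask (TBSCl, imidazole) gives the configurationally robust (2S)-2-({[tert-butyl(dimethyl)silyl]oxy}methyl)butanal F4. Marshall propargylation of this aldehyde with 12 under the conditions of step 6 gives (3S,4S,5S)-3-({[tert-butyl(dimethyl)silyl]oxy}methyl)-5-methylnon-6-yn-4-ol F5. Bu4NF in THF gives (2S,3S,4S)-2-ethyl-4-methyloct-5-yne-1,3-diol F6. Selective oxidation of the primary alcohol (2,2,6,6-tetramethylpiperidin-1-oxyl (cat.), PhI(OAc)2, CH2Cl2) gives (2R,3S,4S)-2-ethyl-3-hydroxy-4-methyloct-5-ynal F7, which reacts in the same flask with 4 to give 14.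

Step 10 (hydrozirconation and Negishi coupling). Ethyl is only modestly smaller than the branched C6 substituent, so part of the zirconium may end up on C7, and the excess Cp2Zr(H)Cl that the free diol demands may erode the yield. The fallback is a copper-catalysed protoboration followed by Suzuki–Miyaura coupling; it sets out from 15 and comes back at 24. CuCl (5 mol %), P(p-tolyl)3, NaOt-Bu (cat.), B2pin2 and MeOH in THF add boron and hydrogen cis across the alkyne, boron going to the less hindered ethyl-bearing carbon and the hydroxyls needing no protection. This gives the isolable (2E,4S,5S,6S,7Z)-2,4-diethyl-6-methyl-8-(4,4,5,5-tetramethyl-1,3,2-dioxaborolan-2-yl)deca-2,7-diene-1,5-diol F8, from which any regioisomer can be removed by chromatography. Coupling of F8 with 21 (Pd(PPh3)4, aq. NaOH, THF, 50 °C) gives 24.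

Further compounds
F1 | step 2 | (4S)-4-benzyl-3-[(2R)-2-(hydroxymethyl)butanoyl]-1,3-oxazolidin-2-one | CC[C@H](CO)C(=O)N1[C@@H](Cc2ccccc2)COC1=O
F2 | step 2 | (2R)-2-(hydroxymethyl)-N-methoxy-N-methylbutanamide | CC[C@H](CO)C(=O)N(C)OC
F3 | step 3 | (2S)-2-(hydroxymethyl)butanal | CC[C@@H](CO)C=O
F4 | step 3 | (2S)-2-({[tert-butyl(dimethyl)silyl]oxy}methyl)butanal | CC[C@@H](CO[Si](C)(C)C(C)(C)C)C=O
F5 | step 3 | (3S,4S,5S)-3-({[tert-butyl(dimethyl)silyl]oxy}methyl)-5-methylnon-6-yn-4-ol | CCC#C[C@H](C)[C@H](O)[C@@H](CC)CO[Si](C)(C)C(C)(C)C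
F6 | step 3 | (2S,3S,4S)-2-ethyl-4-methyloct-5-yne-1,3-diol | CCC#C[C@H](C)[C@H](O)[C@@H](CC)CO
F7 | step 3 | (2R,3S,4S)-2-ethyl-3-hydroxy-4-methyloct-5-ynal | CCC#C[C@H](C)[C@H](O)[C@@H](CC)C=O
F8 | step 10 | (2E,4S,5S,6S,7Z)-2,4-diethyl-6-methyl-8-(4,4,5,5-tetramethyl-1,3,2-dioxaborolan-2-yl)deca-2,7-diene-1,5-diol | CC/C(=C\[C@H](C)[C@H](O)[C@@H](CC)/C=C(\CC)CO)B1OC(C)(C)C(C)(C)O1
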